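**Assumption:** the target SMILES contains no stereocentre or other stereo-element, so the compound is achiral and "single enantiomer" requires no stereocontrol.

## Retrosynthetic overview

1. Target 15 ⇒ benzyl ether removal and CHO → CO2H ⇒ depside aldehyde 13 ⇒ ester C–O cut into acid 10 and phenol 11, both made from one aldehyde 9.
2. 9 ⇒ 2,4-bis(benzyloxy)-6-pentylbenzaldehyde 7 (ortho OBn exchanged for OMe under chelation control) ⇒ Vilsmeier C–CHO cut ⇒ arene 5.
3. Key C–C bond: aryl–C1′ of 5 ⇒ aryl bromide 1 + pentanal 2. The aldehyde carbon is used as a carbanion (N–H hydrazone, N2 lost), so two natively electrophilic carbons are joined.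
4. No ring is formed: both benzene rings come intact from 1, and the two halves are joined by esterification in step 7.

## Route

Step 1
Reactants: 1 1,3-bis(benzyloxy)-5-bromobenzene; 2 pentanal
Product: 5 1,3-bis(benzyloxy)-5-pentylbenzene, via pentanal hydrazone 3 (not isolated), via benzylic alkyldiazene 4 (not isolated)
Conditions: 2 (2.0 equiv), N2H4·H2O (2.1 equiv), THF, rt, 1 h, then 4 Å MS; then 1, Ni(cod)2 (10 mol %), PMe3 (20 mol %), DBU (2.0 equiv), THF, 60 °C, 16 h
Reagents that add atoms: none
Why: Proposed new method: a denitrogenative Ni-catalysed cross-coupling in which the N–H hydrazone of an aliphatic aldehyde serves as a traceless C1 carbanion; Ni(0) adds to the Ar–Br bond, the DBU-deprotonated hydrazone binds through N and shifts to its C-bound aza-allyl form, C–C reductive elimination (favoured by small, electron-rich PMe3) gives diazene 4, and base-induced Wolff–Kishner-type loss of N2 leaves the CH2; the closest known reaction type is the Ni(0)/PMe3 coupling of aromatic aldehyde hydrazones with aryl halides to diarylmethanes, the extension being the aliphatic hydrazone, and no stereocentre survives.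

Step 2
Reactants: 5 1,3-bis(benzyloxy)-5-pentylbenzene
Product: 7 2,4-bis(benzyloxy)-6-pentylbenzaldehyde, via aryl iminium chloride 6 (not isolated)
Conditions: POCl3 (1.5 equiv), DMF, 0 → 70 °C, 3 h; then H2O, 50 °C
Reagents that add atoms: N,N-dimethylformamide CN(C)C=O; water O
Why: Vilsmeier–Haack formylation, in which the chloroiminium ion attacks C2 (para to one OBn, ortho to the other) rather than the more hindered C4 between the two ethers, and 6 is hydrolysed on work-up.

Step 3
Reactants: 7 2,4-bis(benzyloxy)-6-pentylbenzaldehyde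
Product: 8 4-(benzyloxy)-2-hydroxy-6-pentylbenzaldehyde
Conditions: MgBr2·OEt2 (3 equiv), toluene/Et2O, 80 °C; then 1 M HCl
Reagents that add atoms: none
Why: Chelation-directed Lewis-acid ether cleavage: Mg2+ bridges the formyl oxygen and the ortho ether oxygen in a six-membered chelate and bromide removes only that benzyl group by SN2, leaving the unchelated 4-OBn.

Step 4
Reactants: 8 4-(benzyloxy)-2-hydroxy-6-pentylbenzaldehyde
Product: 9 4-(benzyloxy)-2-methoxy-6-pentylbenzaldehyde
Conditions: MeI (3 equiv), K2CO3 (2 equiv), DMF, 40 °C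
Reagents that add atoms: iodomethane CI
Why: Williamson ether synthesis on the only acidic site, the hydrogen-bonded phenol, which alkylates cleanly in DMF.

Step 5
Reactants: 9 4-(benzyloxy)-2-methoxy-6-pentylbenzaldehyde
Product: 10 4-(benzyloxy)-2-methoxy-6-pentylbenzoic acid
Conditions: NaClO2, NaH2PO4, 2-methyl-2-butene (excess), t-BuOH/THF/H2O, rt
Reagents that add atoms: sodium chlorite [Na+].[O-]Cl=O
Why: Pinnick oxidation takes the hindered aldehyde to the acid, while the alkene scavenger traps HOCl so the electron-rich ring is not chlorinated and the benzyl ether is inert.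

Step 6
Reactants: 9 4-(benzyloxy)-2-methoxy-6-pentylbenzaldehyde
Product: 11 4-hydroxy-2-methoxy-6-pentylbenzaldehyde
Conditions: H2 (1 atm), 10% Pd/C, EtOAc, rt, stopped after 1 equiv H2
Reagents that add atoms: none
Why: Pd-catalysed hydrogenolysis of the aryl benzyl ether is faster than reduction of the hindered, electron-rich 2,6-disubstituted aldehyde in neutral EtOAc.

Step 7
Reactants: 10 4-(benzyloxy)-2-methoxy-6-pentylbenzoic acid; 11 4-hydroxy-2-methoxy-6-pentylbenzaldehyde
Product: 13 4-formyl-3-methoxy-5-pentylphenyl 4-(benzyloxy)-2-methoxy-6-pentylbenzoate, via mixed trifluoroacetic anhydride 12 (not isolated)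
Conditions: TFAA (3 equiv), dry toluene, rt, 4 h
Reagents that add atoms: none
Why: Mixed-anhydride esterification: the electron-rich 2,6-disubstituted acid forms an acyl trifluoroacetate (acylium-like) that acylates the only free phenol, and neither partner can self-condense.

Step 8
Reactants: 13 4-formyl-3-methoxy-5-pentylphenyl 4-(benzyloxy)-2-methoxy-6-pentylbenzoate
Product: 14 4-{[4-(benzyloxy)-2-methoxy-6-pentylbenzoyl]oxy}-2-methoxy-6-pentylbenzoic acid
Conditions: NaClO2, NaH2PO4, 2-methyl-2-butene (excess), t-BuOH/THF/H2O, rt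
Reagents that add atoms: sodium chlorite [Na+].[O-]Cl=O
Why: Pinnick oxidation at pH 3–4 converts the aldehyde to the acid without touching the aryl ester or the benzyl ether.

Step 9
Reactants: 14 4-{[4-(benzyloxy)-2-methoxy-6-pentylbenzoyl]oxy}-2-methoxy-6-pentylbenzoic acid
Product: 15 4-[(4-hydroxy-2-methoxy-6-pentylbenzoyl)oxy]-2-methoxy-6-pentylbenzoic acid (4-O-demethylplanaic acid)
Conditions: H2 (1 atm), 10% Pd/C, EtOAc, rt
Reagents that add atoms: none
Why: Hydrogenolysis removes the last benzyl ether; the depside ester, the carboxylic acid and the methyl ethers are inert, and the product has no stereocentre.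

## Compound list

1 | 1,3-bis(benzyloxy)-5-bromobenzene | Brc1cc(OCc2ccccc2)cc(OCc2ccccc2)c1 | starting material
2 | pentanal | CCCCC=O | starting material
3 | pentanal hydrazone (pentylidenehydrazine) | CCCCC=NN | intermediate
4 | {1-[3,5-bis(benzyloxy)phenyl]pentyl}diazene (racemic, transient) | CCCCC(N=N)c1cc(OCc2ccccc2)cc(OCc2ccccc2)c1 | intermediate
5 | 1,3-bis(benzyloxy)-5-pentylbenzene | CCCCCc1cc(OCc2ccccc2)cc(OCc2ccccc2)c1 | intermediate
6 | N-{[2,4-bis(benzyloxy)-6-pentylphenyl]methylidene}-N-methylmethanaminium chloride | CCCCCc1cc(OCc2ccccc2)cc(OCc2ccccc2)c1C=[N+](C)C.[Cl-] | intermediate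
7 | 2,4-bis(benzyloxy)-6-pentylbenzaldehyde | CCCCCc1cc(OCc2ccccc2)cc(OCc2ccccc2)c1C=O | intermediate
8 | 4-(benzyloxy)-2-hydroxy-6-pentylbenzaldehyde | CCCCCc1cc(OCc2ccccc2)cc(O)c1C=O | intermediate
9 | 4-(benzyloxy)-2-methoxy-6-pentylbenzaldehyde | CCCCCc1cc(OCc2ccccc2)cc(OC)c1C=O | intermediate
10 | 4-(benzyloxy)-2-methoxy-6-pentylbenzoic acid | CCCCCc1cc(OCc2ccccc2)cc(OC)c1C(=O)O | intermediate
11 | 4-hydroxy-2-methoxy-6-pentylbenzaldehyde | CCCCCc1cc(O)cc(OC)c1C=O | intermediate
12 | 4-(benzyloxy)-2-methoxy-6-pentylbenzoic trifluoroacetic anhydride | CCCCCc1cc(OCc2ccccc2)cc(OC)c1C(=O)OC(=O)C(F)(F)F | intermediate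
13 | 4-formyl-3-methoxy-5-pentylphenyl 4-(benzyloxy)-2-methoxy-6-pentylbenzoate | CCCCCc1cc(OC(=O)c2c(CCCCC)cc(OCc3ccccc3)cc2OC)cc(OC)c1C=O | intermediate
14 | 4-{[4-(benzyloxy)-2-methoxy-6-pentylbenzoyl]oxy}-2-methoxy-6-pentylbenzoic acid | CCCCCc1cc(OC(=O)c2c(CCCCC)cc(OCc3ccccc3)cc2OC)cc(OC)c1C(=O)O | intermediate
15 | 4-[(4-hydroxy-2-methoxy-6-pentylbenzoyl)oxy]-2-methoxy-6-pentylbenzoic acid (4-O-demethylplanaic acid) | CCCCCc1cc(OC(=O)c2c(CCCCC)cc(O)cc2OC)cc(OC)c1C(=O)O | target

## Step count and risks

Total step count: 9. Longest linear sequence: 8 (steps 1, 2, 3, 4, 5 or 6, 7, 8, 9).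

The three steps most likely to fail:

Step 1. The coupling is an untested extension: β-hydride loss at nickel, N-arylation of the hydrazone or azine formation could defeat it. The fallback sets out from 1 and replaces the hydrazone by a nitronate as the C1 carbanion of the pentyl chain. Pd-catalysed arylation of commercial 1-nitropentane with 1 (Pd2(dba)3, 2-(di-tert-butylphosphino)-2′-methylbiphenyl, Cs2CO3, DME, 50 °C) gives 1-[3,5-bis(benzyloxy)phenyl]-1-nitropentane F1. Its secondary benzylic nitro group is then removed by radical denitration (Bu3SnH, AIBN, toluene, 110 °C), and the route is rejoined at 5.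

Step 3. Mono- versus bis-debenzylation may be hard to control, and the liberated benzyl bromide can re-alkylate the phenoxide. The fallback sets out from 7 and inverts the logic: both benzyl groups are removed (BCl3, pentamethylbenzene, CH2Cl2, −78 °C) to give 2,4-dihydroxy-6-pentylbenzaldehyde F2. Only the non-hydrogen-bonded 4-OH is then benzylated (BnBr 1.05 equiv, K2CO3, acetone, rt), and the route is rejoined at 8.

Step 6. The aldehyde may be over-reduced to the benzyl alcohol or the methyl arene. The fallback sets out from 10 and avoids the hydroxy-aldehyde partner altogether. Hydrogenolysis (H2, Pd/C, EtOAc) gives 4-hydroxy-2-methoxy-6-pentylbenzoic acid F3. Alkylation of its carboxylate only (BnBr, KHCO3, DMF, 40 °C) gives benzyl 4-hydroxy-2-methoxy-6-pentylbenzoate F4. Coupling with a second portion of 10 (TFAA, toluene, via 12) gives benzyl 4-{[4-(benzyloxy)-2-methoxy-6-pentylbenzoyl]oxy}-2-methoxy-6-pentylbenzoate F5. Both benzyl groups are then cleaved together (H2, Pd/C, EtOAc), and the route is rejoined at 15, which also bypasses steps 7 and 8.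

## Further compounds

F1 | step 1 | 1-[3,5-bis(benzyloxy)phenyl]-1-nitropentane (racemic) | CCCCC([N+](=O)[O-])c1cc(OCc2ccccc2)cc(OCc2ccccc2)c1
F2 | step 3 | 2,4-dihydroxy-6-pentylbenzaldehyde | CCCCCc1cc(O)cc(O)c1C=O
F3 | step 6 | 4-hydroxy-2-methoxy-6-pentylbenzoic acid | CCCCCc1cc(O)cc(OC)c1C(=O)O
F4 | step 6 | benzyl 4-hydroxy-2-methoxy-6-pentylbenzoate | CCCCCc1cc(O)cc(OC)c1C(=O)OCc1ccccc1
F5 | step 6 | benzyl 4-{[4-(benzyloxy)-2-methoxy-6-pentylbenzoyl]oxy}-2-methoxy-6-pentylbenzoate | CCCCCc1cc(OC(=O)c2c(CCCCC)cc(OCc3ccccc3)cc2OC)cc(OC)c1C(=O)OCc1ccccc1
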